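Read the slope.

| flask | Z | X | remark | time |
|---|---|---|---|---|
| Saturday's | 0.0028 M | 2 equiv | run made earlier |  |
| Wednesday's | 0.0044 M | 2 equiv | run made earlier |  |
| flask | 0.0020 M | 2.00 equiv |  | 2.0 min |

- Saturday's (time / s: Q / %): 10.0: 2.0; 20.0: 7.2; 30.0: 13.5; 50.0: 29.7; 80.0: 53.0
- Wednesday's (time / s: Q / %): 15.0: 4.3; 30.0: 13.7; 40.0: 20.6; 60.0: 37.0; 80.0: 52.5

(readings scatter by 0.3 percentage points)

* how much Q there is at 2.0 min, in percent of the Z charged
* the change that raises the amount of Q at 2.0 min, in percent of the Z charged most ("none" if none brings more than 2 percentage points) (epsilon / alpha / beta / none)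
* amount of Q at 2.0 min, in percent of the Z charged, after beta

- epsilon: doubling the dissolution coefficient of Z, all else as stated
- alpha: doubling the solubility of Z, all else as stated
- beta: doubling the amount of X, all else as stated

In both runs Q climbs along a straight line once a short delay, an induction period in the usual term, is over. From Saturday's readings:

slope = (53.0% − 13.5%) / (80.0 s − 30.0 s) = 0.00790 s⁻¹

This charge slope, the fraction of the Z charged that becomes Q per unit time on the straight stretch, reads 0.00776 s⁻¹ on Wednesday's run, at 1.57 times the charge. Both runs hold X at 2 equiv, so the reckoning here carries the slope to this flask, although its charge lies below both.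

The time scales then stand in a row:

delay, where the line meets zero: 12.9 s
last reading, still on the line: 80.0 s
asked time: 120 s
line reaches the whole charge: 139 s

At the asked time the line stands at 84.6%. Q cannot pass the charge, so the curve has to bend before 139 s. The value at the asked time is an estimate carried over from another charge, not a bound. The runs never vary X alone. If the slope follows X, doubling it brings the line to the whole charge at 76.2 s, so beta is the choice here.

The forecast gives 79%, beta and 93%, holding that “the yield does not depend on the charge”.

The flask gives 74.3%; beta gains 22 percentage points and reaches 96.0%.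

    J ⇌ D (K = 0.195, k = 2.44 s⁻¹)
    X → E (k = 4.76 × 10⁻⁵ s⁻¹)
    X → G (k = 0.0443 s⁻¹)
    D + G → Q (k = 34.6 L mol⁻¹ s⁻¹)
    Z ⇌ J, rate k5*(cs5 - [J]) while solid is left; crystals form when [J] > cs5 (solubility = 0.830 mM, k = 1.20 s⁻¹)

Going into solution could deliver 5976% by 2.0 min into a solution kept empty, while 74.3% passes on to Q, and J stands at 99.2% of saturation at 0.200 min. At 1.00 min, with Z at 13.6%, the line gives 37.2% against 37.6% of Q; at 2.0 min, with Z at 0%, the flask lies 10 points under it.

For the neighbour charged with 0.0012 M of Z, the line gives the same 84.6%, since the charge does not enter it. The computed Q there is 64.1%, with Z at 0% and J at 30.1%.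

All runs were computed on assumed constants; noise was put on by code.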